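**Plan**

1. Retrosynthetic cuts: C8=C17 and C14=C15 (double methylenation), C12=C13 (Wittig), C6–O and C5–H (hydroboration of a C5=C6 alkene), then ring A at C2–C3 and C4–C5 (methyl methacrylate stitched onto ring B), then C10–C1 and C10–C20 (enolate alkylations) and C9–C11 (conjugate addition).
2. Forward order: ring B comes from p-benzoquinone mono(ethylene ketal); ring A is closed onto it in one operation; the C6 oxygen, the side-chain diene and the exocyclic methylene follow.
3. Enabling feature: C2 and C5 are 1,4-related through the quaternary C10 of ring B. A ring ketone at C5 and a primary iodide at C2 (iodo ketone 15) can therefore take up the C3=C4 unit of methyl methacrylate, C3 as radical acceptor and C4 (carrying CH3 and CO2Me) as enolate donor.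
4. Helpers: a dioxolane at C8 (later the methylene-bearing carbon), a PhMe2Si group as masked C12 hydroxyl (inert to radicals, borane and base), and the C5 hydroxyl left by the annulation (removed by dehydration).
5. Stereochemistry: C9 from a copper-catalysed asymmetric conjugate addition; C10 by alkylation anti to the C9 chain; C4 from a chelated chair aldol transition state; C5 and C6 from syn-hydroboration anti to both axial methyls; C12=C13 (E) from a stabilised ylide.

Key step: step 8

Remark: terpenoid numbering is used throughout (ring A = C1–C5, C10; ring B = C5–C10; C18 = ester carbon on C4; C20 = methyl on C10; C11–C15 = chain on C9), also for the monocyclic precursors; compounds 1, 2, 4, 16 and all reagents named are taken to be commercially available; in the SMILES of the zirconium and titanium compounds the cyclopentadienyl rings are drawn σ-bonded and the chloride bridge of the Tebbe reagent as a terminal Ti–Cl bond.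

**Step 1**
Reactants: 1 dimethyl(phenyl)vinylsilane; 2 Cp2Zr(H)Cl (bis(cyclopentadienyl)zirconium chloride hydride)
Product: 3 chloro[2-(dimethylphenylsilyl)ethyl]bis(cyclopentadienyl)zirconium, Cp2Zr(Cl)CH2CH2SiMe2Ph
Conditions: CH2Cl2, rt, argon, until the suspension has cleared (1 in slight excess); the solution is used directly
Reagents that add atoms: none
Why: Hydrozirconation adds Zr–H syn across the terminal alkene with zirconium on the unhindered terminal carbon, so each equivalent of vinylsilane should give one equivalent of the primary alkylzirconocene chloride needed for copper-catalysed conjugate addition.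

**Step 2**
Reactants: 4 1,4-dioxaspiro[4.5]deca-6,9-dien-8-one; 3 chloro[2-(dimethylphenylsilyl)ethyl]bis(cyclopentadienyl)zirconium
Product: 6 (10R)-10-[2-(dimethylphenylsilyl)ethyl]-1,4-dioxaspiro[4.5]dec-6-en-8-one, via chlorozirconocene dienolate 5 (not isolated)
Conditions: CuCl (cat.), AgN(SO2CF3)2 (cat.), BINOL-derived bis(1-phenylethyl)amine phosphoramidite (cat.; the ligand enantiomer that gives (10R)-6), Et2O/CH2Cl2, 0 °C → rt; aq. NH4Cl
Reagents that add atoms: none
Why: Copper–phosphoramidite-catalysed asymmetric conjugate addition of an alkylzirconocene (alkyl transfer from zirconium to the cationic monovalent copper–ligand complex, 1,4-addition, release of the zirconium dienolate) desymmetrises the benzoquinone monoketal; the ligand selects one enantiotopic enone terminus and face and so sets C9, the only source of absolute configuration in the route.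

**Step 3**
Reactants: 6 (10R)-10-[2-(dimethylphenylsilyl)ethyl]-1,4-dioxaspiro[4.5]dec-6-en-8-one
Product: 8 (9S,10S)-10-[2-(dimethylphenylsilyl)ethyl]-9-methyl-1,4-dioxaspiro[4.5]dec-6-en-8-one, via lithium dienolate 7 (not isolated)
Conditions: LDA, THF, −78 °C; MeI, −78 → −20 °C
Reagents that add atoms: iodomethane, CI
Why: Kinetic deprotonation can occur only at the α' CH2 (C10), and alkylation of this cross-conjugated dienolate installs the future C20 methyl; its configuration (trans expected) is immaterial because the centre is planarised again in step 4.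

**Step 4**
Reactants: 8 (9S,10S)-10-[2-(dimethylphenylsilyl)ethyl]-9-methyl-1,4-dioxaspiro[4.5]dec-6-en-8-one
Product: 10 (9S,10S)-9-allyl-10-[2-(dimethylphenylsilyl)ethyl]-9-methyl-1,4-dioxaspiro[4.5]dec-6-en-8-one, via lithium dienolate 9 (not isolated)
Conditions: LDA, THF/DMPU, −78 °C; allyl bromide, −78 → 0 °C
Reagents that add atoms: allyl bromide, C=CCBr
Why: Second ketone α'-alkylation through the tetrasubstituted dienolate; allyl bromide should approach anti to the pseudoaxial C9 chain, giving the quaternary C10 with allyl trans and methyl cis to that chain.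

**Step 5**
Reactants: 10 (9S,10S)-9-allyl-10-[2-(dimethylphenylsilyl)ethyl]-9-methyl-1,4-dioxaspiro[4.5]dec-6-en-8-one
Product: 12 (6S,7S)-7-allyl-6-[2-(dimethylphenylsilyl)ethyl]-7-methyl-1,4-dioxaspiro[4.5]decan-8-one, via copper enolate 11 (not isolated)
Conditions: [(Ph3P)CuH]6 (hexameric triphenylphosphine copper hydride), toluene, H2O (few equiv), rt
Reagents that add atoms: none
Why: Copper hydride conjugate reduction is selective for the enone over the isolated allyl alkene, and the carbonyl next to the quaternary centre is shielded from 1,2-attack.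

**Step 6**
Reactants: 12 (6S,7S)-7-allyl-6-[2-(dimethylphenylsilyl)ethyl]-7-methyl-1,4-dioxaspiro[4.5]decan-8-one
Product: 14 (6S,7S)-6-[2-(dimethylphenylsilyl)ethyl]-7-(2-hydroxyethyl)-7-methyl-1,4-dioxaspiro[4.5]decan-8-one, via keto aldehyde 13 (not isolated)
Conditions: O3, CH2Cl2/MeOH, NaHCO3, −78 °C; then NaBH4, −78 → −40 °C
Reagents that add atoms: ozone, [O-][O+]=O
Why: Ozonolysis cleaves the only alkene, and borohydride at low temperature reduces the peroxidic intermediates and the aldehyde but should spare the hindered α-quaternary ketone.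

**Step 7**
Reactants: 14 (6S,7S)-6-[2-(dimethylphenylsilyl)ethyl]-7-(2-hydroxyethyl)-7-methyl-1,4-dioxaspiro[4.5]decan-8-one
Product: 15 (6S,7S)-6-[2-(dimethylphenylsilyl)ethyl]-7-(2-iodoethyl)-7-methyl-1,4-dioxaspiro[4.5]decan-8-one
Conditions: I2, PPh3, imidazole, CH2Cl2, 0 °C → rt
Reagents that add atoms: iodine, II
Why: Appel iodination of the primary alcohol under buffered conditions; the open hydroxy ketone, in equilibrium with its five-membered hemiketal, is drained through the irreversible substitution.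

**Step 8**
Reactants: 15 (6S,7S)-6-[2-(dimethylphenylsilyl)ethyl]-7-(2-iodoethyl)-7-methyl-1,4-dioxaspiro[4.5]decan-8-one; 16 methyl methacrylate
Product: 20 methyl (1S,4aS,5S,8aR)-5-[2-(dimethylphenylsilyl)ethyl]-6,6-(ethylenedioxy)-8a-hydroxy-1,4a-dimethyldecahydronaphthalene-1-carboxylate (trans-fused; C5–OH anti to C20; C4 methyl syn to C20), via primary alkyl radical 17 (not isolated), via tertiary ester radical 18 (not isolated), via manganese ester enolate 19 (not isolated)
Conditions: Mn powder, PbCl2 (cat.), Me3SiCl (cat.), 16 (excess), THF/DMF, 25 °C; cold dilute aq. HCl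
Reagents that add atoms: none
Why: Manganese activated by PbCl2 and Me3SiCl reduces the primary iodide to the C2 radical 17, which adds to the CH2 terminus of 16 (C2–C3) to give the tertiary ester radical 18; this is reduced to the manganese enolate 19, which adds to the C5 ketone (C4–C5), a radical–polar crossover. The closest known reaction type is the manganese/lead-mediated three-component coupling of alkyl iodides, acrylates and ketones, used here with iodide and ketone in one molecule so that it becomes a [4+2] annulation. Ring A closes in the aldol step as a 6-(enolexo)-exo-trig addition to the carbonyl. C4 and C5 are set in a metal-bridged chair transition state fused to the ring-B chair: with C1 equatorial on C10 and the C20 methyl axial, the enolate reaches the C5 carbonyl (trans fusion, O5 axial), and C18, tied to O5 through manganese, must lie gauche to O5, which places CO2Me equatorial and the C4 methyl axial, syn to C20; because this tertiary aldolate forms reversibly, the chelated trans-fused isomer is expected to accumulate. Their absolute sense follows from C10, and C5 is re-set later, so only the C4/C10 relationship has to be right. The step needs addition of 17 to 16 to outrun its reduction or hydrogen transfer (excess 16; 17 has no unsaturation within reach) and attack on a single carbonyl (C8 is masked as the dioxolane, and the side chain carries the inert silyl group in place of an alkene or alcohol).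

**Step 9**
Reactants: 20 methyl (1S,4aS,5S,8aR)-5-[2-(dimethylphenylsilyl)ethyl]-6,6-(ethylenedioxy)-8a-hydroxy-1,4a-dimethyldecahydronaphthalene-1-carboxylate
Product: 22 methyl (1S,4aS,5S)-5-[2-(dimethylphenylsilyl)ethyl]-6,6-(ethylenedioxy)-1,4a-dimethyl-1,2,3,4,4a,5,6,7-octahydronaphthalene-1-carboxylate (C5=C6 alkene), via tertiary chlorosulfite 21 (not isolated)
Conditions: SOCl2, pyridine, CH2Cl2, −20 → 0 °C
Reagents that add atoms: none
Why: Chlorosulfite formation and pyridine-mediated anti elimination of the axial tertiary alcohol can engage only the axial hydrogen on C6, since C4 and C10 are quaternary, and should give the C5=C6 alkene without a free C5 cation that could trigger methyl migration.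

**Step 10**
Reactants: 22 methyl (1S,4aS,5S)-5-[2-(dimethylphenylsilyl)ethyl]-6,6-(ethylenedioxy)-1,4a-dimethyl-1,2,3,4,4a,5,6,7-octahydronaphthalene-1-carboxylate
Product: 24 methyl (1S,4aR,5S,8R,8aS)-5-[2-(dimethylphenylsilyl)ethyl]-6,6-(ethylenedioxy)-8-hydroxy-1,4a-dimethyldecahydronaphthalene-1-carboxylate (trans-decalin; equatorial 6-OH), via C6 alkylborane 23 (not isolated)
Conditions: BH3·THF, THF, 0 °C → rt; then H2O2, aq. NaHCO3, 0 °C
Reagents that add atoms: hydrogen peroxide, OO
Why: Hydroboration–oxidation: borane adds syn with boron on the less substituted C6 from the face opposite the axial methyls on C4 and C10, so C5–H and the C6 oxygen (retention on oxidation) both end up anti to C20, giving the trans ring fusion and the equatorial 6-hydroxyl.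

**Step 11**
Reactants: 24 methyl (1S,4aR,5S,8R,8aS)-5-[2-(dimethylphenylsilyl)ethyl]-6,6-(ethylenedioxy)-8-hydroxy-1,4a-dimethyldecahydronaphthalene-1-carboxylate
Product: 25 methyl (1S,4aR,5S,8R,8aS)-8-acetoxy-5-[2-(dimethylphenylsilyl)ethyl]-6,6-(ethylenedioxy)-1,4a-dimethyldecahydronaphthalene-1-carboxylate
Conditions: Ac2O, DMAP (cat.), pyridine, CH2Cl2, rt
Reagents that add atoms: acetic anhydride, CC(=O)OC(C)=O
Why: DMAP-catalysed O-acylation caps the hydroxyl before it can lactonise onto the peri C18 ester.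

**Step 12**
Reactants: 25 methyl (1S,4aR,5S,8R,8aS)-8-acetoxy-5-[2-(dimethylphenylsilyl)ethyl]-6,6-(ethylenedioxy)-1,4a-dimethyldecahydronaphthalene-1-carboxylate
Product: 27 methyl (1S,4aR,5S,8R,8aS)-8-acetoxy-6,6-(ethylenedioxy)-5-(2-hydroxyethyl)-1,4a-dimethyldecahydronaphthalene-1-carboxylate, via acetoxysilane 26 (not isolated)
Conditions: KBr, AcOOH, NaOAc, AcOH, rt
Reagents that add atoms: peracetic acid, CC(=O)OO
Why: Fleming–Tamao oxidation: bromodesilylation of the phenyl group gives an acetoxysilane whose alkyl group migrates from silicon to oxygen with retention, unmasking the C12 alcohol under buffered conditions that should leave acetate, ester and dioxolane intact.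

**Step 13**
Reactants: 27 methyl (1S,4aR,5S,8R,8aS)-8-acetoxy-6,6-(ethylenedioxy)-5-(2-hydroxyethyl)-1,4a-dimethyldecahydronaphthalene-1-carboxylate
Product: 28 methyl (1S,4aR,5S,8R,8aS)-8-acetoxy-6,6-(ethylenedioxy)-1,4a-dimethyl-5-(2-oxoethyl)decahydronaphthalene-1-carboxylate
Conditions: Dess–Martin periodinane, NaHCO3, CH2Cl2, rt
Reagents that add atoms: none
Why: Dess–Martin oxidation of the primary alcohol to the aldehyde under buffered, non-epimerising conditions.

**Step 14**
Reactants: 28 methyl (1S,4aR,5S,8R,8aS)-8-acetoxy-6,6-(ethylenedioxy)-1,4a-dimethyl-5-(2-oxoethyl)decahydronaphthalene-1-carboxylate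
Product: 29 methyl (1S,4aR,5S,8R,8aS)-8-acetoxy-6,6-(ethylenedioxy)-1,4a-dimethyl-5-[(2E)-3-methyl-4-oxobut-2-en-1-yl]decahydronaphthalene-1-carboxylate
Conditions: Ph3P=C(CH3)CHO, toluene, 80 °C
Reagents that add atoms: 2-(triphenylphosphoranylidene)propanal, CC(C=O)=P(c1ccccc1)(c1ccccc1)c1ccccc1
Why: Wittig reaction with the stabilised α-branched ylide should give the trisubstituted enal with E geometry, setting the C12=C13 configuration.

**Step 15**
Reactants: 29 methyl (1S,4aR,5S,8R,8aS)-8-acetoxy-6,6-(ethylenedioxy)-1,4a-dimethyl-5-[(2E)-3-methyl-4-oxobut-2-en-1-yl]decahydronaphthalene-1-carboxylate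
Product: 30 methyl (1S,4aR,5S,8R,8aS)-8-acetoxy-1,4a-dimethyl-5-[(2E)-3-methyl-4-oxobut-2-en-1-yl]-6-oxodecahydronaphthalene-1-carboxylate
Conditions: 1 M aq. HCl/THF, rt
Reagents that add atoms: water, O
Why: Acid-catalysed ketal hydrolysis releases the C8 ketone; mild aqueous acid should be tolerated by acetate and enal, and C9, now epimerisable, already holds the favoured equatorial chain.

**Step 16**
Reactants: 30 methyl (1S,4aR,5S,8R,8aS)-8-acetoxy-1,4a-dimethyl-5-[(2E)-3-methyl-4-oxobut-2-en-1-yl]-6-oxodecahydronaphthalene-1-carboxylate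
Product: 31 methyl (1S,4aS,5R,8R,8aS)-8-acetoxy-1,4a-dimethyl-6-methylidene-5-[(2E)-3-methylpenta-2,4-dien-1-yl]decahydronaphthalene-1-carboxylate (CNP0212193.1)
Conditions: Tebbe reagent Cp2Ti(μ-CH2)(μ-Cl)AlMe2 (2.5 equiv), pyridine (cat.), THF/toluene, −40 → 0 °C
Reagents that add atoms: Tebbe reagent Cp2Ti(μ-CH2)(μ-Cl)AlMe2, C[Al](C)C[Ti](Cl)(C1C=CC=C1)C1C=CC=C1
Why: Titanium methylidene (Tebbe) olefination converts both the hindered enolisable C8 ketone and the enal aldehyde into methylenes under non-basic conditions, which avoids β-elimination of the C6 acetate, and with only a slight excess over two equivalents at low temperature the two esters should remain untouched.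

**Compound list**

1 | dimethyl(phenyl)vinylsilane | C=C[Si](C)(C)c1ccccc1 | starting material
2 | Cp2Zr(H)Cl, bis(cyclopentadienyl)zirconium chloride hydride | [H][Zr](Cl)(C1C=CC=C1)C1C=CC=C1 | starting material
3 | chloro[2-(dimethylphenylsilyl)ethyl]bis(cyclopentadienyl)zirconium, Cp2Zr(Cl)CH2CH2SiMe2Ph | C[Si](C)(CC[Zr](Cl)(C1C=CC=C1)C1C=CC=C1)c1ccccc1 | intermediate
4 | 1,4-dioxaspiro[4.5]deca-6,9-dien-8-one (p-benzoquinone mono(ethylene ketal)) | O=C1C=CC2(C=C1)OCCO2 | starting material
5 | chlorozirconocene dienolate of 6 (not isolated) | C[Si](C)(c1ccccc1)CC[C@@H]2C3(OCCO3)C=CC(O[Zr](Cl)(C4C=CC=C4)C4C=CC=C4)=C2 | intermediate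
6 | (10R)-10-[2-(dimethylphenylsilyl)ethyl]-1,4-dioxaspiro[4.5]dec-6-en-8-one | C[Si](C)(c1ccccc1)CC[C@@H]2C3(OCCO3)C=CC(=O)C2 | intermediate
7 | lithium dienolate of 6 (not isolated) | C[Si](C)(c1ccccc1)CC[C@@H]2C3(OCCO3)C=CC(O[Li])=C2 | intermediate
8 | (9S,10S)-10-[2-(dimethylphenylsilyl)ethyl]-9-methyl-1,4-dioxaspiro[4.5]dec-6-en-8-one | C[Si](C)(c1ccccc1)CC[C@@H]2C3(OCCO3)C=CC(=O)[C@H]2C | intermediate
9 | lithium dienolate of 8 (not isolated) | C[Si](C)(c1ccccc1)CC[C@@H]2C3(OCCO3)C=CC(O[Li])=C2C | intermediate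
10 | (9S,10S)-9-allyl-10-[2-(dimethylphenylsilyl)ethyl]-9-methyl-1,4-dioxaspiro[4.5]dec-6-en-8-one | C[Si](C)(c1ccccc1)CC[C@@H]2C3(OCCO3)C=CC(=O)[C@@]2(C)CC=C | intermediate
11 | copper enolate of 12 (not isolated; phosphine ligands omitted) | C[Si](C)(c1ccccc1)CC[C@@H]2C3(OCCO3)CC=C(O[Cu])[C@@]2(C)CC=C | intermediate
12 | (6S,7S)-7-allyl-6-[2-(dimethylphenylsilyl)ethyl]-7-methyl-1,4-dioxaspiro[4.5]decan-8-one | C[Si](C)(c1ccccc1)CC[C@@H]2C3(OCCO3)CCC(=O)[C@@]2(C)CC=C | intermediate
13 | 2-[(6S,7S)-6-[2-(dimethylphenylsilyl)ethyl]-7-methyl-8-oxo-1,4-dioxaspiro[4.5]decan-7-yl]acetaldehyde (not isolated) | C[Si](C)(c1ccccc1)CC[C@@H]2C3(OCCO3)CCC(=O)[C@@]2(C)CC=O | intermediate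
14 | (6S,7S)-6-[2-(dimethylphenylsilyl)ethyl]-7-(2-hydroxyethyl)-7-methyl-1,4-dioxaspiro[4.5]decan-8-one | C[Si](C)(c1ccccc1)CC[C@@H]2C3(OCCO3)CCC(=O)[C@@]2(C)CCO | intermediate
15 | (6S,7S)-6-[2-(dimethylphenylsilyl)ethyl]-7-(2-iodoethyl)-7-methyl-1,4-dioxaspiro[4.5]decan-8-one | C[Si](C)(c1ccccc1)CC[C@@H]2C3(OCCO3)CCC(=O)[C@@]2(C)CCI | intermediate
16 | methyl methacrylate | C=C(C)C(=O)OC | starting material
17 | primary C2 radical from 15 (not isolated) | C[Si](C)(c1ccccc1)CC[C@@H]2C3(OCCO3)CCC(=O)[C@@]2(C)C[CH2] | intermediate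
18 | tertiary ester radical, adduct of 17 and 16 (not isolated) | C[Si](C)(c1ccccc1)CC[C@@H]2C3(OCCO3)CCC(=O)[C@@]2(C)CCC[C](C)C(=O)OC | intermediate
19 | manganese ester enolate (not isolated) | C[Si](C)(c1ccccc1)CC[C@@H]2C3(OCCO3)CCC(=O)[C@@]2(C)CCCC(C)=C(OC)O[Mn]I | intermediate
20 | methyl (1S,4aS,5S,8aR)-5-[2-(dimethylphenylsilyl)ethyl]-6,6-(ethylenedioxy)-8a-hydroxy-1,4a-dimethyldecahydronaphthalene-1-carboxylate | C[Si](C)(c1ccccc1)CC[C@@H]2C3(OCCO3)CC[C@@]4(O)[C@@]2(C)CCC[C@]4(C)C(=O)OC | intermediate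
21 | tertiary chlorosulfite of 20 (not isolated) | C[Si](C)(c1ccccc1)CC[C@@H]2C3(OCCO3)CC[C@@]4(OS(=O)Cl)[C@@]2(C)CCC[C@]4(C)C(=O)OC | intermediate
22 | methyl (1S,4aS,5S)-5-[2-(dimethylphenylsilyl)ethyl]-6,6-(ethylenedioxy)-1,4a-dimethyl-1,2,3,4,4a,5,6,7-octahydronaphthalene-1-carboxylate | C[Si](C)(c1ccccc1)CC[C@@H]2C3(OCCO3)CC=C4[C@@]2(C)CCC[C@]4(C)C(=O)OC | intermediate
23 | C6 alkylborane from 22 (not isolated) | C[Si](C)(c1ccccc1)CC[C@@H]2C3(OCCO3)C[C@@H](B)[C@H]4[C@@]2(C)CCC[C@]4(C)C(=O)OC | intermediate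
24 | methyl (1S,4aR,5S,8R,8aS)-5-[2-(dimethylphenylsilyl)ethyl]-6,6-(ethylenedioxy)-8-hydroxy-1,4a-dimethyldecahydronaphthalene-1-carboxylate | C[Si](C)(c1ccccc1)CC[C@@H]2C3(OCCO3)C[C@@H](O)[C@H]4[C@@]2(C)CCC[C@]4(C)C(=O)OC | intermediate
25 | methyl (1S,4aR,5S,8R,8aS)-8-acetoxy-5-[2-(dimethylphenylsilyl)ethyl]-6,6-(ethylenedioxy)-1,4a-dimethyldecahydronaphthalene-1-carboxylate | C[Si](C)(c1ccccc1)CC[C@@H]2C3(OCCO3)C[C@@H](OC(C)=O)[C@H]4[C@@]2(C)CCC[C@]4(C)C(=O)OC | intermediate
26 | acetoxysilane from 25 (not isolated) | CC(=O)O[Si](C)(C)CC[C@@H]2C3(OCCO3)C[C@@H](OC(C)=O)[C@H]4[C@@]2(C)CCC[C@]4(C)C(=O)OC | intermediate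
27 | methyl (1S,4aR,5S,8R,8aS)-8-acetoxy-6,6-(ethylenedioxy)-5-(2-hydroxyethyl)-1,4a-dimethyldecahydronaphthalene-1-carboxylate | OCC[C@@H]2C3(OCCO3)C[C@@H](OC(C)=O)[C@H]4[C@@]2(C)CCC[C@]4(C)C(=O)OC | intermediate
28 | methyl (1S,4aR,5S,8R,8aS)-8-acetoxy-6,6-(ethylenedioxy)-1,4a-dimethyl-5-(2-oxoethyl)decahydronaphthalene-1-carboxylate | O=CC[C@@H]2C3(OCCO3)C[C@@H](OC(C)=O)[C@H]4[C@@]2(C)CCC[C@]4(C)C(=O)OC | intermediate
29 | methyl (1S,4aR,5S,8R,8aS)-8-acetoxy-6,6-(ethylenedioxy)-1,4a-dimethyl-5-[(2E)-3-methyl-4-oxobut-2-en-1-yl]decahydronaphthalene-1-carboxylate | O=C/C(C)=C/C[C@@H]2C3(OCCO3)C[C@@H](OC(C)=O)[C@H]4[C@@]2(C)CCC[C@]4(C)C(=O)OC | intermediate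
30 | methyl (1S,4aR,5S,8R,8aS)-8-acetoxy-1,4a-dimethyl-5-[(2E)-3-methyl-4-oxobut-2-en-1-yl]-6-oxodecahydronaphthalene-1-carboxylate | O=C/C(C)=C/C[C@@H]2C(=O)C[C@@H](OC(C)=O)[C@H]4[C@@]2(C)CCC[C@]4(C)C(=O)OC | intermediate
31 | methyl (1S,4aS,5R,8R,8aS)-8-acetoxy-1,4a-dimethyl-6-methylidene-5-[(2E)-3-methylpenta-2,4-dien-1-yl]decahydronaphthalene-1-carboxylate (CNP0212193.1) | C=C/C(C)=C/C[C@@H]1C(=C)C[C@@H](OC(C)=O)[C@H]2[C@@]1(C)CCC[C@]2(C)C(=O)OC | target

**Step count and risks**

Total step count: 16. Longest linear sequence: 16 steps (1 → 31); counted from dienone 4 it is 15.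

Steps most likely to fail:

Step 8. The primary radical may be reduced or may abstract hydrogen before it adds to the acrylate, the acrylate may telomerise, the hindered aldol closure may revert, or closure through a cis-fused transition state may erode control at C4. The fallback sets out from allyl ketone 12 and comes back at hydroxy ester 20. Hydroboration of the terminal alkene with 9-BBN and buffered peroxide oxidation gives the primary alcohol F1. Dess–Martin oxidation gives the keto aldehyde F2. Wittig olefination with methyl 2-(triphenylphosphoranylidene)propanoate gives the (E)-α-methyl enoate F3. Conjugate reduction of F3 with [(Ph3P)CuH]6 then generates the C4 enolate regiospecifically as its copper derivative, and its intramolecular aldol addition to the C5 ketone (reductive aldol cyclisation, same chelated chair) should deliver 20.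

Step 10. Borane may add slowly or with poor facial control to the hindered trisubstituted alkene, may reduce the C18 ester, or the new hydroxyl may lactonise onto that ester during oxidative work-up. The fallback sets out from alkene 22 and comes back at acetate 25. Epoxidation with mCPBA on the face opposite the two axial methyls gives the 5,6-epoxide F4. BF3·OEt2-promoted Meinwald rearrangement (C6-to-C5 hydride shift) followed by DBU equilibration gives the trans-fused 6-ketone F5. NaBH4 delivers hydride from the open face to give the axial 6-alcohol F6, which cannot lactonise. Mitsunobu inversion with acetic acid (PPh3, DIAD) should then give 25 directly.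

Step 2. Alkyl transfer from zirconium to copper may be sluggish for the β-silyl alkyl group, the dienone may be consumed by a second addition, or the enantioselectivity may be insufficient on this dienone. The fallback sets out from dienone 4 and comes back at enone 6. Rhodium-catalysed asymmetric 1,4-addition (Hayashi–Miyaura type; [Rh(cod)Cl]2 and a chiral diene or BINAP ligand) of potassium vinyltrifluoroborate gives the vinyl enone F7. Platinum-catalysed anti-Markovnikov hydrosilylation of the vinyl group with dimethylphenylsilane (Karstedt's catalyst, Pt2[(CH2=CHSiMe2)2O]3) should then give 6.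

**Further compounds**

F1 | step 8 | (6S,7S)-6-[2-(dimethylphenylsilyl)ethyl]-7-(3-hydroxypropyl)-7-methyl-1,4-dioxaspiro[4.5]decan-8-one | C[Si](C)(c1ccccc1)CC[C@@H]2C3(OCCO3)CCC(=O)[C@@]2(C)CCCO
F2 | step 8 | 3-[(6S,7S)-6-[2-(dimethylphenylsilyl)ethyl]-7-methyl-8-oxo-1,4-dioxaspiro[4.5]decan-7-yl]propanal | C[Si](C)(c1ccccc1)CC[C@@H]2C3(OCCO3)CCC(=O)[C@@]2(C)CCC=O
F3 | step 8 | methyl (2E)-5-[(6S,7S)-6-[2-(dimethylphenylsilyl)ethyl]-7-methyl-8-oxo-1,4-dioxaspiro[4.5]decan-7-yl]-2-methylpent-2-enoate | C[Si](C)(c1ccccc1)CC[C@@H]2C3(OCCO3)CCC(=O)[C@@]2(C)CC/C=C(\C)C(=O)OC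
F4 | step 10 | 5,6-epoxide of 22 (oxygen anti to the C20 methyl) | C[Si](C)(c1ccccc1)CC[C@@H]2C3(OCCO3)C[C@@H]5[C@@]4(O5)[C@@]2(C)CCC[C@]4(C)C(=O)OC
F5 | step 10 | trans-fused 6-ketone (C5–H anti to the C20 methyl) | C[Si](C)(c1ccccc1)CC[C@@H]2C3(OCCO3)CC(=O)[C@H]4[C@@]2(C)CCC[C@]4(C)C(=O)OC
F6 | step 10 | C6 epimer of 24 (axial hydroxyl, syn to the C20 methyl) | C[Si](C)(c1ccccc1)CC[C@@H]2C3(OCCO3)C[C@H](O)[C@H]4[C@@]2(C)CCC[C@]4(C)C(=O)OC
F7 | step 2 | (10R)-10-vinyl-1,4-dioxaspiro[4.5]dec-6-en-8-one | C=C[C@@H]1C2(OCCO2)C=CC(=O)C1
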